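**Retrosynthetic overview**

1. Endgame: the C15 malonic half-ester (Meldrum's acid) and the C18 angelate (Yamaguchi) go on last; the C8 carbinol comes from the 8(17)-alkene via its equatorial epoxide, and the axial C19 methyl from deoxygenation of an axial CH2OH.
2. Key disconnection: ring A is opened at C1–C2 and C3–C4; the C2–C3 unit is the vinyl group of vinyltriphenylphosphonium bromide, stitched onto a ring-B keto aldehyde malonate by Michael addition and intramolecular Wittig olefination (Schweizer annulation).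
3. Enabling feature: ring A is functionalised only at quaternary C4, whose two one-carbon branches (C18, C19) can both stand at the ester level and make C4 a malonate carbanion; C1 is a methylene on quaternary C10 and can be a formyl group without α-hydrogen; C2 and C3 are bare methylenes.
4. Ring B is built first from 2-methylcyclohex-2-enone: Pd-catalysed asymmetric allylic alkylation with dimethyl malonate (C5), allylic oxidation, conjugate vinylation (quaternary C10, trans to C5), then aldol, dehydration and conjugate reduction with an aldehyde from methyl hydrogen (R)-3-methylglutarate (C9 side chain, C13).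
5. Ring order: ring B (from the starting cyclohexenone), then ring A (step 13); the trans ring fusion follows from the trans C5/C10 relation set before the annulation.

Key step: step 13

Remark: decalin intermediates are named with labdane locants (ring A: C1–C5 and C10; ring B: C5–C10; side chain C11–C16; C17 on C8; C18 equatorial and C19 axial on C4; C20 on C10); in step 6 the (R,R)-ligand is assigned from the Trost mnemonic, and its mirror image would be used if the opposite sense of induction were found.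

**Route**

Step 1
Reactants: 1 methyl hydrogen (R)-3-methylglutarate
Product: 2 methyl (3R)-5-hydroxy-3-methylpentanoate
Conditions: BH3·SMe2, THF, 0 °C to rt; MeOH, aqueous work-up
Reagents that add atoms: none
Why: Chemoselective borane reduction of a carboxylic acid in the presence of an ester (via the acyloxyborane) should give the hydroxy ester and leave the C3 stereocentre untouched.

Step 2
Reactants: 2 methyl (3R)-5-hydroxy-3-methylpentanoate
Product: 3 methyl (3R)-5-{[tert-butyl(diphenyl)silyl]oxy}-3-methylpentanoate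
Conditions: TBDPSCl, imidazole, CH2Cl2, rt
Reagents that add atoms: tert-butyl(chloro)diphenylsilane CC(C)(C)[Si](Cl)(c1ccccc1)c1ccccc1
Why: Standard silylation of a primary alcohol gives a TBDPS ether, chosen because it should survive TiCl4, LiAlH4, DIBAL-H and radical conditions further on.

Step 3
Reactants: 3 methyl (3R)-5-{[tert-butyl(diphenyl)silyl]oxy}-3-methylpentanoate
Product: 4 (3R)-5-{[tert-butyl(diphenyl)silyl]oxy}-3-methylpentanal
Conditions: DIBAL-H (1.05 equiv), CH2Cl2, −78 °C; Rochelle salt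
Reagents that add atoms: none
Why: DIBAL-H half-reduction of the methyl ester at −78 °C stops at the aluminium hemiacetal, which collapses to the aldehyde on work-up.

Step 4
Reactants: 5 2-methylcyclohex-2-en-1-one
Product: 6 rac-2-methylcyclohex-2-en-1-ol
Conditions: NaBH4, CeCl3·7H2O, MeOH, 0 °C
Reagents that add atoms: none
Why: Luche reduction gives clean 1,2-reduction of the enone, and the racemic alcohol is sufficient because step 6 passes through a symmetric allyl intermediate.

Step 5
Reactants: 6 rac-2-methylcyclohex-2-en-1-ol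
Product: 7 rac-methyl 2-methylcyclohex-2-en-1-yl carbonate
Conditions: ClCO2Me, pyridine, CH2Cl2, 0 °C
Reagents that add atoms: methyl chloroformate COC(=O)Cl
Why: Acylation of the allylic alcohol gives an allylic carbonate, which ionises under neutral conditions and supplies its own methoxide base in the next step.

Step 6
Reactants: 7 rac-methyl 2-methylcyclohex-2-en-1-yl carbonate
Product: 8 dimethyl 2-[(1R)-2-methylcyclohex-2-en-1-yl]propanedioate
Conditions: dimethyl malonate (1.5 equiv), [Pd(C3H5)Cl]2 (2.5 mol%), (R,R)-DACH-phenyl Trost ligand (7.5 mol%), CH2Cl2, rt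
Reagents that add atoms: dimethyl malonate COC(=O)CC(=O)OC
Why: Trost asymmetric allylic alkylation: zerovalent palladium ionises both enantiomers of 7 to the same meso 2-methylcyclohexenyl complex and the chiral ligand steers the malonate to one of the two enantiotopic allyl termini, which sets the C5 stereocentre (1R in 8).

Step 7
Reactants: 8 dimethyl 2-[(1R)-2-methylcyclohex-2-en-1-yl]propanedioate
Product: 9 dimethyl 2-[(1R)-2-methyl-4-oxocyclohex-2-en-1-yl]propanedioate
Conditions: t-BuOOH (5 equiv), dirhodium tetracaprolactamate Rh2(C6H10NO)4 (1 mol%), K2CO3 (0.5 equiv), CH2Cl2, rt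
Reagents that add atoms: tert-butyl hydroperoxide CC(C)(C)OO
Why: Radical allylic C–H oxidation (Doyle conditions) should occur at the unhindered ring methylene next to the alkene CH and give the conjugated enone without moving the double bond, the tertiary allylic C–H being shielded by the malonyl group.

Step 8
Reactants: 9 dimethyl 2-[(1R)-2-methyl-4-oxocyclohex-2-en-1-yl]propanedioate
Product: 10 dimethyl 2-[(1R,2R)-2-ethenyl-2-methyl-4-(trimethylsilyloxy)cyclohex-3-en-1-yl]propanedioate
Conditions: CH2=CHMgBr (2.3 equiv), CuBr·SMe2 (20 mol%), Me3SiCl (3 equiv), THF, −78 to −40 °C; Et3N, cold aqueous NaHCO3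
Reagents that add atoms: vinylmagnesium bromide C=C[Mg]Br; chlorotrimethylsilane C[Si](C)(C)Cl
Why: Copper-catalysed conjugate addition with silyl trapping: the first equivalent of Grignard reagent only deprotonates the malonate, the vinyl group then adds to the β-carbon anti to the pseudoaxial C5 substituent, which sets quaternary C10 with vinyl trans to the malonyl group, and the enolate is fixed regiospecifically as the silyl enol ether.

Step 9
Reactants: 10 dimethyl 2-[(1R,2R)-2-ethenyl-2-methyl-4-(trimethylsilyloxy)cyclohex-3-en-1-yl]propanedioate; 4 (3R)-5-{[tert-butyl(diphenyl)silyl]oxy}-3-methylpentanal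
Product: 11 dimethyl 2-[(1R,2R)-3-[(3R)-5-{[tert-butyl(diphenyl)silyl]oxy}-1-hydroxy-3-methylpentyl]-2-ethenyl-2-methyl-4-oxocyclohexyl]propanedioate (epimer mixture at ring C3 and at the carbinol carbon)
Conditions: TiCl4 (1.1 equiv), CH2Cl2, −78 °C
Reagents that add atoms: none
Why: Mukaiyama aldol addition under Lewis-acid conditions forms the C9–C11 bond only at the regiodefined enol ether carbon and tolerates the acidic malonate C–H; the two new centres need no control because one is removed in step 10 and the other is epimerisable.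

Step 10
Reactants: 11 dimethyl 2-[(1R,2R)-3-[(3R)-5-{[tert-butyl(diphenyl)silyl]oxy}-1-hydroxy-3-methylpentyl]-2-ethenyl-2-methyl-4-oxocyclohexyl]propanedioate
Product: 13 dimethyl 2-[(1R,2R)-3-[(3S)-5-{[tert-butyl(diphenyl)silyl]oxy}-3-methylpentylidene]-2-ethenyl-2-methyl-4-oxocyclohexyl]propanedioate (E/Z mixture), via mesylate 12 (not isolated)
Conditions: MsCl, Et3N (4 equiv), CH2Cl2, 0 °C to rt
Reagents that add atoms: none
Why: Mesylation followed by E1cB elimination with the weak base triethylamine gives the conjugated alkylidene ketone without generating the malonate anion, which could otherwise add to the new enone.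

Step 11
Reactants: 13 dimethyl 2-[(1R,2R)-3-[(3S)-5-{[tert-butyl(diphenyl)silyl]oxy}-3-methylpentylidene]-2-ethenyl-2-methyl-4-oxocyclohexyl]propanedioate
Product: 14 dimethyl 2-[(1R,2R,3S)-3-[(3S)-5-{[tert-butyl(diphenyl)silyl]oxy}-3-methylpentyl]-2-ethenyl-2-methyl-4-oxocyclohexyl]propanedioate
Conditions: [(Ph3P)CuH]6 (0.3 equiv), benzene, H2O (2 equiv), rt
Reagents that add atoms: none
Why: Stryker conjugate reduction delivers hydride only to the enone β-carbon and spares the vinyl group, esters and ketone; C9 is set by protonation and, being epimerisable, should settle in the equatorial arrangement cis to the malonyl branch that is drawn.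

Step 12
Reactants: 14 dimethyl 2-[(1R,2R,3S)-3-[(3S)-5-{[tert-butyl(diphenyl)silyl]oxy}-3-methylpentyl]-2-ethenyl-2-methyl-4-oxocyclohexyl]propanedioate
Product: 15 dimethyl 2-[(1R,2R,3S)-3-[(3S)-5-{[tert-butyl(diphenyl)silyl]oxy}-3-methylpentyl]-2-formyl-2-methyl-4-oxocyclohexyl]propanedioate
Conditions: O3, CH2Cl2/MeOH, −78 °C; Me2S
Reagents that add atoms: ozone [O-][O+]=O
Why: Ozonolysis of the only C=C bond with reductive work-up unveils the formyl group on quaternary C10, which has no α-hydrogen.

Step 13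
Reactants: 15 dimethyl 2-[(1R,2R,3S)-3-[(3S)-5-{[tert-butyl(diphenyl)silyl]oxy}-3-methylpentyl]-2-formyl-2-methyl-4-oxocyclohexyl]propanedioate
Product: 18 dimethyl (5S,9S,10R,13S)-15-{[tert-butyl(diphenyl)silyl]oxy}-8-oxo-17-norlabd-1-ene-18,19-dioate, via sodium enolate 16 (not isolated), via phosphonium ylide 17 (not isolated)
Conditions: NaH (1.05 equiv), THF/DMF 4:1, 0 °C; then CH2=CHPPh3Br (1.2 equiv), 0 to 50 °C
Reagents that add atoms: vinyltriphenylphosphonium bromide C=C[P+](c1ccccc1)(c1ccccc1)c1ccccc1.[Br-]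
Why: Sodium hydride removes the malonate C–H (the only proton acidic enough, since the aldehyde on quaternary C10 has no α-hydrogen and the ketone is far less acidic), the soft carbanion 16 adds to the β-carbon of the vinylphosphonium salt (Michael addition, C3–C4 bond) and the resulting non-stabilised ylide 17 attacks the formyl group in an intramolecular Wittig reaction (C1=C2 bond), so the two methylene carbons C2 and C3 are inserted between C4 and C1 in one operation. The closest precedent is the Schweizer cycloalkene annulation of carbonyl-bearing malonates and β-dicarbonyl compounds with vinylphosphonium salts. Ring A is the only ring closed: the ylide carbon attacks the formyl carbon in a 6-exo-trig mode and cycloreversion of the oxaphosphetane gives the cis ring alkene and Ph3PO. No new stereocentre is formed, because C4 becomes quaternary with two identical esters and the trans ring fusion is already fixed by the trans relation of the formyl and malonyl groups at C10 and C5 set in step 8. The step needs the ylide to choose the aldehyde over the C8 ketone, which the higher reactivity of the aldehyde and the six- versus seven-membered closure should secure, and it needs Michael addition instead of carbonyl addition of the malonate, which holds because addition to either carbonyl is reversible and strained whereas addition to the phosphonium salt is irreversible. The equatorial and axial esters at C4 are told apart later by their different steric environment.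

Step 14
Reactants: 18 dimethyl (5S,9S,10R,13S)-15-{[tert-butyl(diphenyl)silyl]oxy}-8-oxo-17-norlabd-1-ene-18,19-dioate
Product: 19 dimethyl (5S,9S,10R,13S)-15-{[tert-butyl(diphenyl)silyl]oxy}-8-oxo-17-norlabdane-18,19-dioate
Conditions: H2 (1 atm), Pd/C, EtOAc, rt
Reagents that add atoms: none
Why: Heterogeneous hydrogenation saturates the cis-disubstituted ring alkene, whereas ketone, esters and silyl ether are inert.

Step 15
Reactants: 19 dimethyl (5S,9S,10R,13S)-15-{[tert-butyl(diphenyl)silyl]oxy}-8-oxo-17-norlabdane-18,19-dioate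
Product: 20 dimethyl (5S,9R,10S,13S)-15-{[tert-butyl(diphenyl)silyl]oxy}labd-8(17)-ene-18,19-dioate
Conditions: Ph3PCH3Br, KOtBu, THF, 0 °C to reflux
Reagents that add atoms: methyltriphenylphosphonium bromide C[P+](c1ccccc1)(c1ccccc1)c1ccccc1.[Br-]
Why: Wittig methylenation of the C8 ketone; the basic medium also equilibrates C9 to the equatorial side chain before the ketone is consumed.

Step 16
Reactants: 20 dimethyl (5S,9R,10S,13S)-15-{[tert-butyl(diphenyl)silyl]oxy}labd-8(17)-ene-18,19-dioate
Product: 21 dimethyl (5S,8S,9S,10R,13S)-15-{[tert-butyl(diphenyl)silyl]oxy}-8,17-epoxylabdane-18,19-dioate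
Conditions: mCPBA, NaHCO3, CH2Cl2, 0 °C
Reagents that add atoms: 3-chloroperoxybenzoic acid OOC(=O)c1cccc(Cl)c1
Why: Prilezhaev epoxidation should occur from the equatorial face because the axial face of C8 is blocked by the syn-axial C10 methyl, which places the epoxide oxygen equatorial and sets C8.

Step 17
Reactants: 21 dimethyl (5S,8S,9S,10R,13S)-15-{[tert-butyl(diphenyl)silyl]oxy}-8,17-epoxylabdane-18,19-dioate
Product: 22 (5S,8S,9S,10R,13S)-15-{[tert-butyl(diphenyl)silyl]oxy}labdane-8,18,19-triol
Conditions: LiAlH4, THF, 0 °C to reflux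
Reagents that add atoms: none
Why: LiAlH4 opens the spiro-epoxide at its unhindered CH2 terminus, so C8 keeps the equatorial oxygen and gains the axial methyl (8S), and it reduces both esters to the 18,19-diol in the same operation.

Step 18
Reactants: 22 (5S,8S,9S,10R,13S)-15-{[tert-butyl(diphenyl)silyl]oxy}labdane-8,18,19-triol
Product: 23 (4S,5S,8S,9S,10R,13S)-15-{[tert-butyl(diphenyl)silyl]oxy}-8,19-dihydroxylabdan-18-yl 2,2-dimethylpropanoate
Conditions: PivCl (1.05 equiv), pyridine, CH2Cl2, −20 to 0 °C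
Reagents that add atoms: pivaloyl chloride CC(C)(C)C(=O)Cl
Why: Acylation with bulky pivaloyl chloride should be selective for the equatorial C18 hydroxymethyl group because the axial C19 hydroxymethyl is screened by the syn-axial C10 methyl and the tertiary alcohol is inert, which makes C4 a defined stereocentre.

Step 19
Reactants: 23 (4S,5S,8S,9S,10R,13S)-15-{[tert-butyl(diphenyl)silyl]oxy}-8,19-dihydroxylabdan-18-yl 2,2-dimethylpropanoate
Product: 24 O-[(4R,5S,8S,9S,10R,13S)-15-{[tert-butyl(diphenyl)silyl]oxy}-18-(2,2-dimethylpropanoyloxy)-8-hydroxylabdan-19-yl] 1H-imidazole-1-carbothioate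
Conditions: 1,1'-thiocarbonyldiimidazole, DMAP (cat.), ClCH2CH2Cl, 70 °C
Reagents that add atoms: 1,1'-thiocarbonyldiimidazole S=C(n1ccnc1)n1ccnc1
Why: Acylation of the remaining primary alcohol with thiocarbonyldiimidazole gives the thiocarbonyl derivative for Barton–McCombie deoxygenation, the tertiary alcohol being too hindered to react.

Step 20
Reactants: 24 O-[(4R,5S,8S,9S,10R,13S)-15-{[tert-butyl(diphenyl)silyl]oxy}-18-(2,2-dimethylpropanoyloxy)-8-hydroxylabdan-19-yl] 1H-imidazole-1-carbothioate
Product: 25 (4S,5S,8S,9S,10R,13S)-15-{[tert-butyl(diphenyl)silyl]oxy}-8-hydroxylabdan-18-yl 2,2-dimethylpropanoate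
Conditions: Bu3SnH, AIBN, toluene, reflux
Reagents that add atoms: none
Why: Barton–McCombie radical deoxygenation: the stannyl radical adds to the thiocarbonyl group, β-scission gives the neopentyl C19 radical, which cannot eliminate or rearrange and abstracts hydrogen from Bu3SnH to give the axial methyl.

Step 21
Reactants: 25 (4S,5S,8S,9S,10R,13S)-15-{[tert-butyl(diphenyl)silyl]oxy}-8-hydroxylabdan-18-yl 2,2-dimethylpropanoate
Product: 26 (4S,5S,8S,9S,10R,13S)-15-{[tert-butyl(diphenyl)silyl]oxy}labdane-8,18-diol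
Conditions: DIBAL-H (3 equiv), CH2Cl2, −78 °C
Reagents that add atoms: none
Why: Reductive cleavage of the pivalate with DIBAL-H frees the C18 alcohol and leaves the silyl ether and the tertiary alcohol untouched.

Step 22
Reactants: 26 (4S,5S,8S,9S,10R,13S)-15-{[tert-butyl(diphenyl)silyl]oxy}labdane-8,18-diol
Product: 27 (4S,5S,8S,9S,10R,13S)-15-{[tert-butyl(diphenyl)silyl]oxy}-8-hydroxylabdan-18-yl (2Z)-2-methylbut-2-enoate
Conditions: angelic acid, 2,4,6-Cl3C6H2COCl, Et3N, toluene, rt; then 26, 80 °C
Reagents that add atoms: angelic acid C/C=C(/C)C(=O)O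
Why: Yamaguchi esterification through the mixed 2,4,6-trichlorobenzoic anhydride acylates the primary neopentyl alcohol without a nucleophilic catalyst, conditions under which the (Z)-geometry of the angeloyl group should be kept, while the tertiary alcohol does not react.

Step 23
Reactants: 27 (4S,5S,8S,9S,10R,13S)-15-{[tert-butyl(diphenyl)silyl]oxy}-8-hydroxylabdan-18-yl (2Z)-2-methylbut-2-enoate
Product: 28 (4S,5S,8S,9S,10R,13S)-8,15-dihydroxylabdan-18-yl (2Z)-2-methylbut-2-enoate
Conditions: HF·pyridine, pyridine, THF, 0 °C to rt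
Reagents that add atoms: none
Why: Fluoride cleavage of the silyl ether with buffered HF·pyridine should leave both the angelate and the tertiary alcohol intact.

Step 24
Reactants: 28 (4S,5S,8S,9S,10R,13S)-8,15-dihydroxylabdan-18-yl (2Z)-2-methylbut-2-enoate
Product: 29 3-{[(4S,5S,8S,9S,10R,13S)-8-hydroxy-18-{[(2Z)-2-methylbut-2-enoyl]oxy}labdan-15-yl]oxy}-3-oxopropanoic acid (CNP0286290.1)
Conditions: Meldrum's acid (1.2 equiv), toluene, 90 °C
Reagents that add atoms: Meldrum's acid CC1(C)OC(=O)CC(=O)O1
Why: Thermal acylation with Meldrum's acid: the primary alcohol opens the dioxanedione ring and loss of acetone gives the malonic acid monoester directly, the tertiary alcohol being unreactive.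

**Compound list**

1 | methyl hydrogen (R)-3-methylglutarate [(3R)-5-methoxy-3-methyl-5-oxopentanoic acid] | COC(=O)C[C@H](C)CC(=O)O | starting material
2 | methyl (3R)-5-hydroxy-3-methylpentanoate | COC(=O)C[C@H](C)CCO | intermediate
3 | methyl (3R)-5-{[tert-butyl(diphenyl)silyl]oxy}-3-methylpentanoate | COC(=O)C[C@H](C)CCO[Si](c1ccccc1)(c1ccccc1)C(C)(C)C | intermediate
4 | (3R)-5-{[tert-butyl(diphenyl)silyl]oxy}-3-methylpentanal | O=CC[C@H](C)CCO[Si](c1ccccc1)(c1ccccc1)C(C)(C)C | intermediate
5 | 2-methylcyclohex-2-en-1-one | CC1=CCCCC1=O | starting material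
6 | rac-2-methylcyclohex-2-en-1-ol | CC1=CCCCC1O | intermediate
7 | rac-methyl 2-methylcyclohex-2-en-1-yl carbonate | COC(=O)OC1CCCC=C1C | intermediate
8 | dimethyl 2-[(1R)-2-methylcyclohex-2-en-1-yl]propanedioate | CC1=CCCC[C@@H]1C(C(=O)OC)C(=O)OC | intermediate
9 | dimethyl 2-[(1R)-2-methyl-4-oxocyclohex-2-en-1-yl]propanedioate | CC1=CC(=O)CC[C@@H]1C(C(=O)OC)C(=O)OC | intermediate
10 | dimethyl 2-[(1R,2R)-2-ethenyl-2-methyl-4-(trimethylsilyloxy)cyclohex-3-en-1-yl]propanedioate | C=C[C@@]1(C)C=C(O[Si](C)(C)C)CC[C@@H]1C(C(=O)OC)C(=O)OC | intermediate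
11 | dimethyl 2-[(1R,2R)-3-[(3R)-5-{[tert-butyl(diphenyl)silyl]oxy}-1-hydroxy-3-methylpentyl]-2-ethenyl-2-methyl-4-oxocyclohexyl]propanedioate (epimers at ring C3 and carbinol carbon) | O=C1CC[C@H](C(C(=O)OC)C(=O)OC)[C@@](C)(C=C)C1C(O)C[C@H](C)CCO[Si](c1ccccc1)(c1ccccc1)C(C)(C)C | intermediate
12 | methanesulfonate of aldol 11 (not isolated) | O=C1CC[C@H](C(C(=O)OC)C(=O)OC)[C@@](C)(C=C)C1C(OS(C)(=O)=O)C[C@H](C)CCO[Si](c1ccccc1)(c1ccccc1)C(C)(C)C | intermediate
13 | dimethyl 2-[(1R,2R)-3-[(3S)-5-{[tert-butyl(diphenyl)silyl]oxy}-3-methylpentylidene]-2-ethenyl-2-methyl-4-oxocyclohexyl]propanedioate (E/Z mixture) | O=C1CC[C@H](C(C(=O)OC)C(=O)OC)[C@@](C)(C=C)C1=CC[C@H](C)CCO[Si](c1ccccc1)(c1ccccc1)C(C)(C)C | intermediate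
14 | dimethyl 2-[(1R,2R,3S)-3-[(3S)-5-{[tert-butyl(diphenyl)silyl]oxy}-3-methylpentyl]-2-ethenyl-2-methyl-4-oxocyclohexyl]propanedioate | O=C1CC[C@H](C(C(=O)OC)C(=O)OC)[C@@](C)(C=C)[C@@H]1CC[C@H](C)CCO[Si](c1ccccc1)(c1ccccc1)C(C)(C)C | intermediate
15 | dimethyl 2-[(1R,2R,3S)-3-[(3S)-5-{[tert-butyl(diphenyl)silyl]oxy}-3-methylpentyl]-2-formyl-2-methyl-4-oxocyclohexyl]propanedioate | O=C1CC[C@H](C(C(=O)OC)C(=O)OC)[C@@](C)(C=O)[C@@H]1CC[C@H](C)CCO[Si](c1ccccc1)(c1ccccc1)C(C)(C)C | intermediate
16 | sodium enolate of malonate 15 (not isolated) | COC(=O)[C-](C(=O)OC)[C@H]1CCC(=O)[C@@H](CC[C@H](C)CCO[Si](c2ccccc2)(c2ccccc2)C(C)(C)C)[C@]1(C)C=O.[Na+] | intermediate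
17 | phosphonium ylide from Michael addition of 16 to the vinylphosphonium salt (not isolated) | COC(=O)C(CC=P(c2ccccc2)(c2ccccc2)c2ccccc2)(C(=O)OC)[C@H]1CCC(=O)[C@@H](CC[C@H](C)CCO[Si](c2ccccc2)(c2ccccc2)C(C)(C)C)[C@]1(C)C=O | intermediate
18 | dimethyl (5S,9S,10R,13S)-15-{[tert-butyl(diphenyl)silyl]oxy}-8-oxo-17-norlabd-1-ene-18,19-dioate (trans-fused) | COC(=O)C1(C(=O)OC)CC=C[C@]2(C)[C@@H]1CCC(=O)[C@H]2CC[C@H](C)CCO[Si](c1ccccc1)(c1ccccc1)C(C)(C)C | intermediate
19 | dimethyl (5S,9S,10R,13S)-15-{[tert-butyl(diphenyl)silyl]oxy}-8-oxo-17-norlabdane-18,19-dioate | COC(=O)C1(C(=O)OC)CCC[C@]2(C)[C@@H]1CCC(=O)[C@H]2CC[C@H](C)CCO[Si](c1ccccc1)(c1ccccc1)C(C)(C)C | intermediate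
20 | dimethyl (5S,9R,10S,13S)-15-{[tert-butyl(diphenyl)silyl]oxy}labd-8(17)-ene-18,19-dioate | COC(=O)C1(C(=O)OC)CCC[C@]2(C)[C@@H]1CCC(=C)[C@H]2CC[C@H](C)CCO[Si](c1ccccc1)(c1ccccc1)C(C)(C)C | intermediate
21 | dimethyl (5S,8S,9S,10R,13S)-15-{[tert-butyl(diphenyl)silyl]oxy}-8,17-epoxylabdane-18,19-dioate (epoxide oxygen equatorial) | COC(=O)C1(C(=O)OC)CCC[C@]2(C)[C@@H]1CC[C@]3(OC3)[C@H]2CC[C@H](C)CCO[Si](c1ccccc1)(c1ccccc1)C(C)(C)C | intermediate
22 | (5S,8S,9S,10R,13S)-15-{[tert-butyl(diphenyl)silyl]oxy}labdane-8,18,19-triol | OCC1(CO)CCC[C@]2(C)[C@@H]1CC[C@](C)(O)[C@H]2CC[C@H](C)CCO[Si](c1ccccc1)(c1ccccc1)C(C)(C)C | intermediate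
23 | (4S,5S,8S,9S,10R,13S)-15-{[tert-butyl(diphenyl)silyl]oxy}-8,19-dihydroxylabdan-18-yl 2,2-dimethylpropanoate | CC(C)(C)C(=O)OC[C@@]1(CO)CCC[C@]2(C)[C@@H]1CC[C@](C)(O)[C@H]2CC[C@H](C)CCO[Si](c1ccccc1)(c1ccccc1)C(C)(C)C | intermediate
24 | O-[(4R,5S,8S,9S,10R,13S)-15-{[tert-butyl(diphenyl)silyl]oxy}-18-(2,2-dimethylpropanoyloxy)-8-hydroxylabdan-19-yl] 1H-imidazole-1-carbothioate | CC(C)(C)C(=O)OC[C@@]1(COC(=S)n3ccnc3)CCC[C@]2(C)[C@@H]1CC[C@](C)(O)[C@H]2CC[C@H](C)CCO[Si](c1ccccc1)(c1ccccc1)C(C)(C)C | intermediate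
25 | (4S,5S,8S,9S,10R,13S)-15-{[tert-butyl(diphenyl)silyl]oxy}-8-hydroxylabdan-18-yl 2,2-dimethylpropanoate | CC(C)(C)C(=O)OC[C@@]1(C)CCC[C@]2(C)[C@@H]1CC[C@](C)(O)[C@H]2CC[C@H](C)CCO[Si](c1ccccc1)(c1ccccc1)C(C)(C)C | intermediate
26 | (4S,5S,8S,9S,10R,13S)-15-{[tert-butyl(diphenyl)silyl]oxy}labdane-8,18-diol | OC[C@@]1(C)CCC[C@]2(C)[C@@H]1CC[C@](C)(O)[C@H]2CC[C@H](C)CCO[Si](c1ccccc1)(c1ccccc1)C(C)(C)C | intermediate
27 | (4S,5S,8S,9S,10R,13S)-15-{[tert-butyl(diphenyl)silyl]oxy}-8-hydroxylabdan-18-yl (2Z)-2-methylbut-2-enoate | C/C=C(/C)C(=O)OC[C@@]1(C)CCC[C@]2(C)[C@@H]1CC[C@](C)(O)[C@H]2CC[C@H](C)CCO[Si](c1ccccc1)(c1ccccc1)C(C)(C)C | intermediate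
28 | (4S,5S,8S,9S,10R,13S)-8,15-dihydroxylabdan-18-yl (2Z)-2-methylbut-2-enoate | C/C=C(/C)C(=O)OC[C@@]1(C)CCC[C@]2(C)[C@@H]1CC[C@](C)(O)[C@H]2CC[C@H](C)CCO | intermediate
29 | 3-{[(4S,5S,8S,9S,10R,13S)-8-hydroxy-18-{[(2Z)-2-methylbut-2-enoyl]oxy}labdan-15-yl]oxy}-3-oxopropanoic acid (CNP0286290.1) | C/C=C(/C)C(=O)OC[C@@]1(C)CCC[C@]2(C)[C@@H]1CC[C@](C)(O)[C@H]2CC[C@H](C)CCOC(=O)CC(=O)O | target

**Step count and risks**

Total step count: 24 steps. Longest linear sequence: 21 steps (steps 4–24, from 2-methylcyclohex-2-en-1-one 5 to 29); steps 1–3 form the side-chain branch that joins in step 9.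

Steps most likely to fail:

Step 7 (allylic oxidation). What may go wrong: poor site selectivity of hydrogen abstraction (ring methylene versus the C10 methyl or the malonate C–H), over-oxidation, and erosion of the C5 configuration by base-induced dienolisation of the γ-substituted enone. The fallback sets out from 8 and comes back at 9. Epoxidation of 8 with mCPBA should give the epoxide dimethyl 2-[(2R)-1-methyl-7-oxabicyclo[4.1.0]heptan-2-yl]propanedioate F1. Opening with PhSeNa (from (PhSe)2 and NaBH4 in EtOH) at the less substituted epoxide carbon should give the hydroxy selenide dimethyl 2-[(1R)-2-hydroxy-2-methyl-3-(phenylselanyl)cyclohexyl]propanedioate F2. Oxidation with H2O2 and syn-elimination of the selenoxide away from the carbinol carbon should give the tertiary allylic alcohol dimethyl 2-[(1R)-2-hydroxy-2-methylcyclohex-3-en-1-yl]propanedioate F3 (Sharpless–Lauer sequence). Oxidative 1,3-transposition with pyridinium chlorochromate (C5H5NH)[CrO3Cl] (Babler–Dauben) then returns enone 9 with unambiguous regiochemistry and under non-basic conditions.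

Step 13 (key annulation). What may go wrong: slow Michael addition of the hindered tertiary malonate carbanion, proton transfer that stops the sequence at the phosphonium salt, or competing carbonyl addition and olefination at the C8 ketone. The fallback sets out from 15 and comes back at 18, making the same two bonds in known separate steps. Chemoselective addition of vinylmagnesium bromide (2.2 equiv, the first being consumed by the malonate C–H) to the aldehyde of 15 at −78 °C should give the allylic alcohol dimethyl 2-[(1R,2R,3S)-3-[(3S)-5-{[tert-butyl(diphenyl)silyl]oxy}-3-methylpentyl]-2-(1-hydroxyprop-2-en-1-yl)-2-methyl-4-oxocyclohexyl]propanedioate F4 (C1–C2 bond; the carbinol centre is a mixture and is destroyed later). Methyl chloroformate and pyridine should give the allylic carbonate dimethyl 2-[(1R,2R,3S)-3-[(3S)-5-{[tert-butyl(diphenyl)silyl]oxy}-3-methylpentyl]-2-{1-[(methoxycarbonyl)oxy]prop-2-en-1-yl}-2-methyl-4-oxocyclohexyl]propanedioate F5. Pd(PPh3)4 (zerovalent palladium) in THF at 60 °C ionises F5 to an allyl complex of divalent palladium, and the malonate, deprotonated by the liberated methoxide, closes the six-membered ring at the distal allyl terminus (intramolecular Tsuji–Trost alkylation, C3–C4 bond; closure at the proximal terminus would need a four-membered ring) to give 18.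

Step 22 (angeloylation). What may go wrong: Z-to-E isomerisation of the angeloyl group to the tiglate during acylation of the hindered neopentyl alcohol, or incomplete acylation. The fallback sets out from 26 and comes back at 27. Esterification of 26 with 2-[bis(2,2,2-trifluoroethoxy)phosphoryl]propanoic acid (DCC, DMAP, CH2Cl2) should give the phosphonate ester (4S,5S,8S,9S,10R,13S)-15-{[tert-butyl(diphenyl)silyl]oxy}-8-hydroxylabdan-18-yl 2-[bis(2,2,2-trifluoroethoxy)phosphoryl]propanoate F6. Still–Gennari olefination with acetaldehyde (KN(SiMe3)2, 18-crown-6, THF, −78 °C) then builds the (Z)-2-methylbut-2-enoate in place and gives 27.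

**Further compounds**

F1 | step 7 | dimethyl 2-[(2R)-1-methyl-7-oxabicyclo[4.1.0]heptan-2-yl]propanedioate (epoxide diastereomers) | CC12OC1CCC[C@@H]2C(C(=O)OC)C(=O)OC
F2 | step 7 | dimethyl 2-[(1R)-2-hydroxy-2-methyl-3-(phenylselanyl)cyclohexyl]propanedioate | CC1(O)C([Se]c2ccccc2)CCC[C@@H]1C(C(=O)OC)C(=O)OC
F3 | step 7 | dimethyl 2-[(1R)-2-hydroxy-2-methylcyclohex-3-en-1-yl]propanedioate | CC1(O)C=CCC[C@@H]1C(C(=O)OC)C(=O)OC
F4 | step 13 | dimethyl 2-[(1R,2R,3S)-3-[(3S)-5-{[tert-butyl(diphenyl)silyl]oxy}-3-methylpentyl]-2-(1-hydroxyprop-2-en-1-yl)-2-methyl-4-oxocyclohexyl]propanedioate | O=C1CC[C@H](C(C(=O)OC)C(=O)OC)[C@@](C)(C(O)C=C)[C@@H]1CC[C@H](C)CCO[Si](c1ccccc1)(c1ccccc1)C(C)(C)C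
F5 | step 13 | dimethyl 2-[(1R,2R,3S)-3-[(3S)-5-{[tert-butyl(diphenyl)silyl]oxy}-3-methylpentyl]-2-{1-[(methoxycarbonyl)oxy]prop-2-en-1-yl}-2-methyl-4-oxocyclohexyl]propanedioate | O=C1CC[C@H](C(C(=O)OC)C(=O)OC)[C@@](C)(C(OC(=O)OC)C=C)[C@@H]1CC[C@H](C)CCO[Si](c1ccccc1)(c1ccccc1)C(C)(C)C
F6 | step 22 | (4S,5S,8S,9S,10R,13S)-15-{[tert-butyl(diphenyl)silyl]oxy}-8-hydroxylabdan-18-yl 2-[bis(2,2,2-trifluoroethoxy)phosphoryl]propanoate | CC(C(=O)OC[C@@]1(C)CCC[C@]2(C)[C@@H]1CC[C@](C)(O)[C@H]2CC[C@H](C)CCO[Si](c1ccccc1)(c1ccccc1)C(C)(C)C)P(=O)(OCC(F)(F)F)OCC(F)(F)F
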